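The runs stem from a simulated flask on assumed constants, noise included.

Two runs stand.

the same everywhere: gas phase 2.9 mM (held)
- north-east: solid substrate 0.022 M; run made earlier
- south-west: solid substrate 0.32 M; run made earlier
- winter: solid substrate 0.20 M; time 6.0 min
- summer: solid substrate 0.054 M; time 6.0 min
- dawn: solid substrate 0.10 M; time 6.0 min
- spring: solid substrate 0.080 M; time 6.0 min
- dusk: solid substrate 0.015 M; time 6.0 min
- autumn: solid substrate 0.040 M; time 6.0 min

| run | time / min | target / % | solid substrate / % |
|---|---|---|---|
| north-east | 0.333 | 3 | 92 |
| north-east | 0.500 | 1 | 86 |
| north-east | 1.00 | 7 | 73 |
| north-east | 1.50 | 8 | 59 |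
| north-east | 2.50 | 22 | 32 |
| north-east | 4.00 | 35 | 1 |
| south-west | 0.667 | 0 | 102 |
| south-west | 1.33 | 0 | 95 |
| south-west | 2.00 | 0 | 97 |
| south-west | 3.00 | 1 | 94 |
| south-west | 4.00 | 2 | 91 |

(each reading ± 1.5 percentage points)

- amounts and yields of target count crystals too
- given per volume of solution although it is solid: solid substrate, crystals
- at the start none of the gas is dissolved
- steps that have been proposed: starting material -> side product; crystals <-> target; target -> over-reaction product; starting material + dissolved gas -> target; solid substrate <-> starting material; gas phase <-> dissolved gas
- at the start none of the solid substrate is in solution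
- what has only dissolved of solid substrate counts as not reacted

1. ranking by amount of target, in percent of the solid substrate charged, from high to low, at 6.0 min (winter / summer / dawn / spring / dusk / autumn)
2. the amount of target, in percent of the solid substrate charged of the flask you put first, at 6.0 min
3. the amount of target, in percent of the solid substrate charged of the flask you put last, at 6.0 min

The north-east flask reads 32% of its solid substrate at 2.50 min. Taken as a steady, zero-order loss, that reading gives a clearing time, the time a charge of solid substrate would need to disappear at that pace:

3.68 min for the north-east charge

The first setting is the charge. By hand, the clearing time grows in proportion to the charge, so a flask with a clearing time beyond the run loses the fraction t/τ of its charge. The south-west flask, with 14.5 times the charge, has 91% left at 4.00 min, a loss read with a scatter of 1.5 percentage points, and its target reads 2% against 35% in the north-east flask.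

The second setting is time. By hand, target follows the lost solid substrate until the charge has cleared. The north-east flask shows this as a share of target per lost solid:

35.4% at 4.00 min

The gas phase is held equal in every flask. My reckoning at 6.0 min is then:

dusk: τ = 2.51 min, reckoned cleared, target 35.4%

autumn: τ = 6.68 min, target 31.8%

winter: τ = 33.4 min, target 6.36%

In this reckoning dusk comes first, its clearing time being shorter than those of autumn and winter.

The forecast, which speaks of “a supply-limited process, probably gas transfer”, gives the same order: dusk > autumn > summer > spring > dawn > winter. It puts the top at 60% (42% to 78%), above my figure for dusk, and the low at 6% (3.5% to 9%).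

The flasks give dusk > autumn > summer > spring > dawn > winter, with top 42.9% and low 6.14%.

    starting material → side product (k = 0.0140 s⁻¹)
    crystals ⇌ target, rate k2*(cs2 - [target]) while solid is left; crystals form when [target] > cs2 (solubility = 24.0 mM, k = 0.350 s⁻¹)
    target → over-reaction product (k = 2.20 × 10⁻⁶ s⁻¹)
    starting material + dissolved gas → target (k = 9.60 M⁻¹ s⁻¹)
    solid substrate ⇌ starting material, rate k5*(cs5 - [starting material]) while solid is left; crystals form when [starting material] > cs5 (solubility = 42.0 mM, k = 0.00250 s⁻¹)
    gas phase ⇌ dissolved gas, rate k6*(csat - [dissolved gas]) (kL = 0.0190 s⁻¹)

Dusk, reckoned clear after 2.51 min, holds 0% solid substrate at 6.00 min, and its target stands above my figure and below the forecast's. The neighbour is the dusk flask with 0.037 M of solid substrate. Its clearing time is 6.18 min, slightly longer than the run. The reckoning leaves 2.96% of the charge as solid substrate and gives target 34.4%. The neighbour holds 6.64% solid substrate at 6.00 min, and its target is 33.2%.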